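**Retrosynthetic overview** (benzoxepine numbering: O1, C2 bearing CMe2OH, C3, C4 bearing the angelate, C5 bearing =CH2, C5a, C6–C9, C9a)
1. The oxepine is the only ring made and is closed last through O1–C2: the C9a phenoxide opens a side-chain (R)-2,2-dimethyloxirane 7-exo, which leaves the epoxide oxygen as the tertiary alcohol.
2. Enabling feature: on the benzo ring O1 (on C9a) is para to the C7 hydroxyl and ortho to the C9 hydroxyl, with the C8 methyl between the two hydroxyls. The ring is therefore the reduced form of the 2-hydroxy-1,4-benzoquinone that a symmetric 5-substituted 2-methylresorcinol gives on Teuber oxidation, so the O1 oxygen is installed and released as the nucleophile in one flask, with no regiochemistry to control and no phenol protecting group left at the end.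
3. Before that: the C2/CMe2 epoxide by Shi epoxidation of a prenyl group; the C4 angelate by Yamaguchi esterification; the C5a–C5 bond by Suzuki coupling of an aryl boronate (Ir C–H borylation of bis-TIPS 2-methylresorcinol) with an enol triflate that already holds C5=CH2.
4. C4 (R) comes from methyl (R)-glycidate, opened at its CH2 by 2-methyl-1-propenylmagnesium bromide (C3–C2 bond).

Key step: step 13

Assumption (chemistry): the D-fructose-derived Shi ketone is taken to give the (R)-epoxide of the prenyl group, as its spiro transition-state model predicts for trisubstituted alkenes; if the sense were opposite, the L-series ketone would be used in step 11.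

**Step 1**
Reactants: 1 2-methylresorcinol
Product: 2 2,6-bis(triisopropylsilyloxy)toluene
Conditions: TIPSCl, imidazole, DMF, 50 °C
Reagents that add atoms: chlorotriisopropylsilane, CC(C)[Si](Cl)(C(C)C)C(C)C
Why: Silyl ether formation on both phenols gives protection that is stable to base, Pd and organometallics and is removed by fluoride in step 12 without touching ester or epoxide.

**Step 2**
Reactants: 2 2,6-bis(triisopropylsilyloxy)toluene
Product: 3 2-[4-methyl-3,5-bis(triisopropylsilyloxy)phenyl]-4,4,5,5-tetramethyl-1,3,2-dioxaborolane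
Conditions: [Ir(OMe)(cod)]2 (cat.), dtbpy (cat.), B2pin2, THF, 80 °C
Reagents that add atoms: bis(pinacolato)diboron, CC1(C)OB(B2OC(C)(C)C(C)(C)O2)OC1(C)C
Why: Iridium-catalysed aromatic C–H borylation is sterically controlled and should go only to the one C–H without an ortho substituent, para to the methyl group, which becomes C5a.

**Step 3**
Reactants: 4 methyl (R)-glycidate; 5 2-methyl-1-propenylmagnesium bromide
Product: 6 methyl (2R)-2-hydroxy-5-methylhex-4-enoate
Conditions: CuI (10 mol%), THF, −40 °C; aq. NH4Cl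
Reagents that add atoms: none
Why: Copper-catalysed SN2 opening of the terminal epoxide carbon by the alkenyl Grignard reagent forms the C3–C2 bond and breaks no bond at the C–O stereocentre, so the future C4 keeps its (R) configuration from the chiral pool.

**Step 4**
Reactants: 6 methyl (2R)-2-hydroxy-5-methylhex-4-enoate
Product: 7 methyl (2R)-5-methyl-2-(triethylsilyloxy)hex-4-enoate
Conditions: TESCl, imidazole, CH2Cl2, 0 °C to rt
Reagents that add atoms: chlorotriethylsilane, CC[Si](Cl)(CC)CC
Why: Silyl ether formation; TES is chosen for the secondary alcohol because mild acid later removes it selectively in the presence of the aryl TIPS ethers.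

**Step 5**
Reactants: 7 methyl (2R)-5-methyl-2-(triethylsilyloxy)hex-4-enoate
Product: 8 (2R)-N-methoxy-N,5-dimethyl-2-(triethylsilyloxy)hex-4-enamide
Conditions: MeNH(OMe)·HCl, i-PrMgCl, THF, −20 to 0 °C
Reagents that add atoms: N,O-dimethylhydroxylamine hydrochloride, CNOC.Cl
Why: Aminolysis of the ester by the magnesium amide (Weinreb amide formation) should proceed without enolising the α-silyloxy centre and prepares a clean single addition.

**Step 6**
Reactants: 8 (2R)-N-methoxy-N,5-dimethyl-2-(triethylsilyloxy)hex-4-enamide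
Product: 9 (3R)-6-methyl-3-(triethylsilyloxy)hept-5-en-2-one
Conditions: MeMgBr, THF, −10 °C; aq. NH4Cl
Reagents that add atoms: methylmagnesium bromide, C[Mg]Br
Why: Weinreb ketone synthesis: the chelated tetrahedral adduct stops at mono-addition and releases the ketone only on work-up, so the α-stereocentre is never exposed to base as a ketone; the new methyl becomes the exocyclic methylene carbon.

**Step 7**
Reactants: 9 (3R)-6-methyl-3-(triethylsilyloxy)hept-5-en-2-one
Product: 10 (3R)-6-methyl-3-(triethylsilyloxy)hepta-1,5-dien-2-yl trifluoromethanesulfonate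
Conditions: KHMDS, THF, −78 °C; then PhNTf2, −78 to −40 °C
Reagents that add atoms: N-phenylbis(trifluoromethanesulfonimide), O=S(=O)(N(c1ccccc1)S(=O)(=O)C(F)(F)F)C(F)(F)F
Why: Kinetic deprotonation by the bulky amide should occur at the methyl group rather than at the hindered α-silyloxy methine, and O-triflation of that enolate (enol triflate formation) fixes the C5=CH2 unit without touching the stereocentre.

**Step 8**
Reactants: 10 (3R)-6-methyl-3-(triethylsilyloxy)hepta-1,5-dien-2-yl trifluoromethanesulfonate; 3 2-[4-methyl-3,5-bis(triisopropylsilyloxy)phenyl]-4,4,5,5-tetramethyl-1,3,2-dioxaborolane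
Product: 11 triethyl{[(3R)-6-methyl-2-[4-methyl-3,5-bis(triisopropylsilyloxy)phenyl]hepta-1,5-dien-3-yl]oxy}silane
Conditions: Pd(dppf)Cl2 (5 mol%), K3PO4, dioxane/H2O, 50 °C
Reagents that add atoms: none
Why: Suzuki–Miyaura coupling of the aryl pinacol boronate with the alkenyl triflate forms the C5a–C5 bond directly at the 1,1-disubstituted alkene level; the allylic silyl ether is not ionised by Pd(0), so C4 is retained.

**Step 9**
Reactants: 11 triethyl{[(3R)-6-methyl-2-[4-methyl-3,5-bis(triisopropylsilyloxy)phenyl]hepta-1,5-dien-3-yl]oxy}silane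
Product: 12 (3R)-6-methyl-2-[4-methyl-3,5-bis(triisopropylsilyloxy)phenyl]hepta-1,5-dien-3-ol
Conditions: PPTS (cat.), MeOH/CH2Cl2, 0 °C
Reagents that add atoms: none
Why: Acid-catalysed methanolysis of the secondary alkyl TES ether (silyl ether solvolysis) is much faster than that of aryl TIPS ethers, so only the C4 hydroxyl should be released.

**Step 10**
Reactants: 12 (3R)-6-methyl-2-[4-methyl-3,5-bis(triisopropylsilyloxy)phenyl]hepta-1,5-dien-3-ol; 13 angelic acid, (2Z)-2-methylbut-2-enoic acid
Product: 14 (3R)-6-methyl-2-[4-methyl-3,5-bis(triisopropylsilyloxy)phenyl]hepta-1,5-dien-3-yl (2Z)-2-methylbut-2-enoate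
Conditions: 13, 2,4,6-trichlorobenzoyl chloride, Et3N, toluene, rt; then 12, 75 °C
Reagents that add atoms: none
Why: Yamaguchi esterification through the mixed 2,4,6-trichlorobenzoic anhydride acylates hindered secondary alcohols with angelic acid without a nucleophilic amine catalyst, which should keep the (Z) geometry from drifting to the tiglate.

**Step 11**
Reactants: 14 (3R)-6-methyl-2-[4-methyl-3,5-bis(triisopropylsilyloxy)phenyl]hepta-1,5-dien-3-yl (2Z)-2-methylbut-2-enoate
Product: 15 (2R)-1-[(2R)-3,3-dimethyloxiran-2-yl]-3-[4-methyl-3,5-bis(triisopropylsilyloxy)phenyl]but-3-en-2-yl (2Z)-2-methylbut-2-enoate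
Conditions: D-fructose-derived Shi ketone (30 mol%), Oxone, K2CO3, Bu4NHSO4, MeCN/DMM/aq. Na2B4O7–EDTA (pH 10.5), 0 °C
Reagents that add atoms: potassium peroxymonosulfate (active component of Oxone), [K+].[O-]S(=O)(=O)OO
Why: Shi asymmetric epoxidation by the chiral dioxirane (spiro transition state) should set the epoxide CH carbon, the future C2, as (R) under catalyst control, and should select the electron-rich trisubstituted alkene because the 1,1-disubstituted aryl alkene is a poor substrate class that is further deactivated by its allylic acyloxy group and the angelate alkene is electron-poor.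

**Step 12**
Reactants: 15 (2R)-1-[(2R)-3,3-dimethyloxiran-2-yl]-3-[4-methyl-3,5-bis(triisopropylsilyloxy)phenyl]but-3-en-2-yl (2Z)-2-methylbut-2-enoate
Product: 16 (2R)-3-(3,5-dihydroxy-4-methylphenyl)-1-[(2R)-3,3-dimethyloxiran-2-yl]but-3-en-2-yl (2Z)-2-methylbut-2-enoate
Conditions: TBAF, AcOH, THF, 0 °C
Reagents that add atoms: none
Why: Fluoride cleavage of the aryl silyl ethers (desilylation), buffered with acetic acid, should free the symmetric resorcinol while epoxide and angelate stay intact; both hydroxyls are meta to the side chain and cannot reach the epoxide.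

**Step 13**
Reactants: 16 (2R)-3-(3,5-dihydroxy-4-methylphenyl)-1-[(2R)-3,3-dimethyloxiran-2-yl]but-3-en-2-yl (2Z)-2-methylbut-2-enoate
Product: 19 (2S,4R)-7,9-dihydroxy-2-(2-hydroxypropan-2-yl)-8-methyl-5-methylidene-2,3,4,5-tetrahydro-1-benzoxepin-4-yl (2Z)-2-methylbut-2-enoate (target), via hydroxyquinone epoxide 17 (not isolated), via benzenetriol epoxide 18 (not isolated)
Conditions: (KSO3)2NO, KH2PO4, MeCN/H2O, 0 °C; then, same flask under Ar, Na2S2O4, K2CO3 (pH ≈ 10), degassed, 0 to 35 °C; NaH2PO4 quench
Reagents that add atoms: Fremy's salt (potassium nitrosodisulfonate), [K+].[K+].[O]N(S(=O)(=O)[O-])S(=O)(=O)[O-]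
Why: Fremy's radical removes a phenolic hydrogen of the symmetric resorcinol, a second equivalent couples through oxygen at the para carbon (the future C9a) and loses imidodisulfonate to give hydroxy-p-quinone 17, which dithionite reduces to benzenetriol 18, whose C9a phenoxide attacks the epoxide CH (C2) from the back. The closest known reaction types are the Teuber oxidation of 5-alkylresorcinols to 2-hydroxy-1,4-benzoquinones, dithionite reduction of quinones, and base-mediated opening of a side-chain 2,2-dimethyloxirane by an ortho-phenoxide to a 2-(2-hydroxypropan-2-yl)benzoxepane; only their sequence in one flask is specific here, chosen so that the vinyl-substituted quinone is never concentrated. The oxepine ring closes 7-exo-tet. C2 is controlled by the (R)-epoxide from step 11 through SN2 inversion, which gives (S) and leaves the epoxide oxygen as the tertiary alcohol, while C4 is not involved. The step needs one site of arene oxidation, one attacking oxygen and exo opening: the two open ring positions of 16 are equivalent by symmetry, only the C9a oxygen can reach C2 in a seven-membered ring (the C9 oxygen would need eight, the C7 oxygen cannot reach), and under basic SN2 conditions the secondary C2 is preferred over the quaternary CMe2 carbon (8-endo). The angelate should survive carbonate at pH 10 and at most 35 °C because acyl transfer to a phenol is uphill, and dithionite with exclusion of air protects the electron-rich triol and product from re-oxidation.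

**Compound list**
1 | 2-methylresorcinol | Cc1c(O)cccc1O | starting material
2 | 2,6-bis(triisopropylsilyloxy)toluene | Cc1c(O[Si](C(C)C)(C(C)C)C(C)C)cccc1O[Si](C(C)C)(C(C)C)C(C)C | intermediate
3 | 2-[4-methyl-3,5-bis(triisopropylsilyloxy)phenyl]-4,4,5,5-tetramethyl-1,3,2-dioxaborolane | Cc1c(O[Si](C(C)C)(C(C)C)C(C)C)cc(B2OC(C)(C)C(C)(C)O2)cc1O[Si](C(C)C)(C(C)C)C(C)C | intermediate
4 | methyl (R)-glycidate | COC(=O)[C@H]1CO1 | starting material
5 | 2-methyl-1-propenylmagnesium bromide | CC(C)=C[Mg]Br | starting material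
6 | methyl (2R)-2-hydroxy-5-methylhex-4-enoate | COC(=O)[C@H](O)CC=C(C)C | intermediate
7 | methyl (2R)-5-methyl-2-(triethylsilyloxy)hex-4-enoate | COC(=O)[C@H](O[Si](CC)(CC)CC)CC=C(C)C | intermediate
8 | (2R)-N-methoxy-N,5-dimethyl-2-(triethylsilyloxy)hex-4-enamide | CON(C)C(=O)[C@H](O[Si](CC)(CC)CC)CC=C(C)C | intermediate
9 | (3R)-6-methyl-3-(triethylsilyloxy)hept-5-en-2-one | CC(=O)[C@H](O[Si](CC)(CC)CC)CC=C(C)C | intermediate
10 | (3R)-6-methyl-3-(triethylsilyloxy)hepta-1,5-dien-2-yl trifluoromethanesulfonate | C=C(OS(=O)(=O)C(F)(F)F)[C@H](O[Si](CC)(CC)CC)CC=C(C)C | intermediate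
11 | triethyl{[(3R)-6-methyl-2-[4-methyl-3,5-bis(triisopropylsilyloxy)phenyl]hepta-1,5-dien-3-yl]oxy}silane | C=C(c1cc(O[Si](C(C)C)(C(C)C)C(C)C)c(C)c(O[Si](C(C)C)(C(C)C)C(C)C)c1)[C@H](O[Si](CC)(CC)CC)CC=C(C)C | intermediate
12 | (3R)-6-methyl-2-[4-methyl-3,5-bis(triisopropylsilyloxy)phenyl]hepta-1,5-dien-3-ol | C=C(c1cc(O[Si](C(C)C)(C(C)C)C(C)C)c(C)c(O[Si](C(C)C)(C(C)C)C(C)C)c1)[C@H](O)CC=C(C)C | intermediate
13 | angelic acid, (2Z)-2-methylbut-2-enoic acid | C/C=C(/C)C(=O)O | starting material
14 | (3R)-6-methyl-2-[4-methyl-3,5-bis(triisopropylsilyloxy)phenyl]hepta-1,5-dien-3-yl (2Z)-2-methylbut-2-enoate | C=C(c1cc(O[Si](C(C)C)(C(C)C)C(C)C)c(C)c(O[Si](C(C)C)(C(C)C)C(C)C)c1)[C@@H](CC=C(C)C)OC(=O)/C(C)=C\C | intermediate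
15 | (2R)-1-[(2R)-3,3-dimethyloxiran-2-yl]-3-[4-methyl-3,5-bis(triisopropylsilyloxy)phenyl]but-3-en-2-yl (2Z)-2-methylbut-2-enoate | C=C(c1cc(O[Si](C(C)C)(C(C)C)C(C)C)c(C)c(O[Si](C(C)C)(C(C)C)C(C)C)c1)[C@@H](C[C@H]1OC1(C)C)OC(=O)/C(C)=C\C | intermediate
16 | (2R)-3-(3,5-dihydroxy-4-methylphenyl)-1-[(2R)-3,3-dimethyloxiran-2-yl]but-3-en-2-yl (2Z)-2-methylbut-2-enoate | C=C(c1cc(O)c(C)c(O)c1)[C@@H](C[C@H]1OC1(C)C)OC(=O)/C(C)=C\C | intermediate
17 | (2R)-1-[(2R)-3,3-dimethyloxiran-2-yl]-3-(5-hydroxy-4-methyl-3,6-dioxocyclohexa-1,4-dien-1-yl)but-3-en-2-yl (2Z)-2-methylbut-2-enoate | C=C(C1=CC(=O)C(C)=C(O)C1=O)[C@@H](C[C@H]1OC1(C)C)OC(=O)/C(C)=C\C | intermediate (not isolated)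
18 | (2R)-1-[(2R)-3,3-dimethyloxiran-2-yl]-3-(2,3,5-trihydroxy-4-methylphenyl)but-3-en-2-yl (2Z)-2-methylbut-2-enoate | C=C(c1cc(O)c(C)c(O)c1O)[C@@H](C[C@H]1OC1(C)C)OC(=O)/C(C)=C\C | intermediate (not isolated)
19 | (2S,4R)-7,9-dihydroxy-2-(2-hydroxypropan-2-yl)-8-methyl-5-methylidene-2,3,4,5-tetrahydro-1-benzoxepin-4-yl (2Z)-2-methylbut-2-enoate | C=C1c2cc(O)c(C)c(O)c2O[C@H](C(C)(C)O)C[C@H]1OC(=O)/C(C)=C\C | target

**Totals**
Total steps: 13. Longest linear sequence: 11 steps (steps 3–13, from methyl (R)-glycidate 4); the aryl branch (steps 1–2) joins at step 8.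

**Steps most likely to fail, with fallbacks**

Step 13. The transient vinyl-substituted hydroxyquinone may be lost before it is reduced (dimerisation, bisulfite addition, opening of the epoxide by its own acidic enol), and ring closure may be too slow at a pH the angelate tolerates. The fallback sets out from 14 and comes back at 18; it installs the C9a oxygen earlier and without a quinone. Compound 14 is desilylated (TBAF/AcOH) to the resorcinol triene ester F1. This is formylated ortho to a hydroxyl (MgCl2, Et3N, paraformaldehyde; Casnati–Skattebøl conditions, the two open positions being equivalent) to the salicylaldehyde F2. Dakin oxidation (H2O2, aq. NaHCO3, Na2S2O4 wash) should give the benzenetriol F3, which is silylated at once (TBSCl, imidazole) to the tris-TBS ether F4. Shi epoxidation as in step 11 should give the tris-TBS epoxide F5. TBAF/AcOH followed by K2CO3 under argon then releases 18, which closes to 19 by the same 7-exo opening.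

Step 11. The dioxirane may also attack the aryl-conjugated C5=CH2 alkene or the electron-rich ring, so that chemoselectivity is lost. The fallback sets out from 10 and comes back at 15; it makes the epoxide while the molecule holds only one nucleophilic alkene. Shi epoxidation of 10, whose triflate-bearing alkene is electron-poor and inert, should give the epoxy enol triflate F6. Suzuki coupling with 3 under the conditions of step 8 should give the epoxy styrene TES ether F7. The TES group is removed with pyridine-buffered HF·pyridine (THF, 0 °C), which should spare aryl TIPS ethers and the trisubstituted epoxide, to give the epoxy alcohol F8. Yamaguchi esterification with 13 as in step 10 returns to 15.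

Step 10. The activated angelate may isomerise to the (E)-tiglate, or acylation of the hindered allylic alcohol may stall. The fallback sets out from 12 and comes back at 14; it builds the (Z)-alkene on the substrate instead of carrying it through an activation. Compound 12 is esterified with 2-[bis(2,2,2-trifluoroethoxy)phosphoryl]propanoic acid (DCC, DMAP) to the phosphonate ester F9. Still–Gennari olefination (KHMDS, 18-crown-6, acetaldehyde, THF, −78 °C) should then deliver the (Z)-2-methylbut-2-enoate 14 under kinetic control.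

**Further compounds**
F1 | step 13 | (3R)-2-(3,5-dihydroxy-4-methylphenyl)-6-methylhepta-1,5-dien-3-yl (2Z)-2-methylbut-2-enoate | C=C(c1cc(O)c(C)c(O)c1)[C@@H](CC=C(C)C)OC(=O)/C(C)=C\C
F2 | step 13 | (3R)-2-(2-formyl-3,5-dihydroxy-4-methylphenyl)-6-methylhepta-1,5-dien-3-yl (2Z)-2-methylbut-2-enoate | C=C(c1cc(O)c(C)c(O)c1C=O)[C@@H](CC=C(C)C)OC(=O)/C(C)=C\C
F3 | step 13 | (3R)-6-methyl-2-(2,3,5-trihydroxy-4-methylphenyl)hepta-1,5-dien-3-yl (2Z)-2-methylbut-2-enoate | C=C(c1cc(O)c(C)c(O)c1O)[C@@H](CC=C(C)C)OC(=O)/C(C)=C\C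
F4 | step 13 | (3R)-6-methyl-2-[4-methyl-2,3,5-tris(tert-butyldimethylsilyloxy)phenyl]hepta-1,5-dien-3-yl (2Z)-2-methylbut-2-enoate | C=C(c1cc(O[Si](C)(C)C(C)(C)C)c(C)c(O[Si](C)(C)C(C)(C)C)c1O[Si](C)(C)C(C)(C)C)[C@@H](CC=C(C)C)OC(=O)/C(C)=C\C
F5 | step 13 | (2R)-1-[(2R)-3,3-dimethyloxiran-2-yl]-3-[4-methyl-2,3,5-tris(tert-butyldimethylsilyloxy)phenyl]but-3-en-2-yl (2Z)-2-methylbut-2-enoate | C=C(c1cc(O[Si](C)(C)C(C)(C)C)c(C)c(O[Si](C)(C)C(C)(C)C)c1O[Si](C)(C)C(C)(C)C)[C@@H](C[C@H]1OC1(C)C)OC(=O)/C(C)=C\C
F6 | step 11 | (3R)-4-[(2R)-3,3-dimethyloxiran-2-yl]-3-(triethylsilyloxy)but-1-en-2-yl trifluoromethanesulfonate | C=C(OS(=O)(=O)C(F)(F)F)[C@H](O[Si](CC)(CC)CC)C[C@H]1OC1(C)C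
F7 | step 11 | {[(2R)-1-[(2R)-3,3-dimethyloxiran-2-yl]-3-[4-methyl-3,5-bis(triisopropylsilyloxy)phenyl]but-3-en-2-yl]oxy}triethylsilane | C=C(c1cc(O[Si](C(C)C)(C(C)C)C(C)C)c(C)c(O[Si](C(C)C)(C(C)C)C(C)C)c1)[C@H](O[Si](CC)(CC)CC)C[C@H]1OC1(C)C
F8 | step 11 | (2R)-1-[(2R)-3,3-dimethyloxiran-2-yl]-3-[4-methyl-3,5-bis(triisopropylsilyloxy)phenyl]but-3-en-2-ol | C=C(c1cc(O[Si](C(C)C)(C(C)C)C(C)C)c(C)c(O[Si](C(C)C)(C(C)C)C(C)C)c1)[C@H](O)C[C@H]1OC1(C)C
F9 | step 10 | (3R)-6-methyl-2-[4-methyl-3,5-bis(triisopropylsilyloxy)phenyl]hepta-1,5-dien-3-yl 2-[bis(2,2,2-trifluoroethoxy)phosphoryl]propanoate (both epimers at the phosphonate carbon) | C=C(c1cc(O[Si](C(C)C)(C(C)C)C(C)C)c(C)c(O[Si](C(C)C)(C(C)C)C(C)C)c1)[C@@H](CC=C(C)C)OC(=O)C(C)P(=O)(OCC(F)(F)F)OCC(F)(F)F
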